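The route rests on disconnecting the hydroazulene at the quaternary fusion carbon C3a: C3a, with its neighbours C4 and C8a, is read as a former cyclopropane whose two alkenyl arms (C5=C6 and C8=C7) lie on the same face. In one operation a rhodium carbenoid at C8a adds across a tethered C3a=C4 alkene, closing the five-membered ring (C1–C3, C3a, C8a), and the resulting cis-divinylcyclopropane ring-expands by Cope rearrangement (C8a–C4 broken, C6–C7 formed) to the seven-membered ring (C3a–C8a), fixing C3a. The precursor is an acyclic vinyl diazoketone tethered to an E-configured 2-siloxydiene; its ketone (C1) and enol ether (C5) later carry the side chain and the allylic acetate.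

Key step: step 8

Remarks on the chemistry
- Azulene numbering is used for the bicycle throughout (C1 bears the side chain, C3a the methyl group, C5 the ring acetate, C6 the exocyclic methylene, C8a the fusion hydrogen). β denotes the face of the C3a methyl group and α the opposite face. The target is 3aβ-methyl, 8aα-H (trans-fused), 1α-H (side chain β), 5α-OAc.
- Assumption: Rh2(S-PTAD)4 is taken to give (3aR)-15 in step 8. If it gives the antipode, Rh2(R-PTAD)4 is used.
- Assumption: the acetate aldol addition in step 16 is taken to follow the facial preference of α-branched saturated aldehydes.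
- The siloxydiene is installed at the ester stage because a silyl triflate and an amine base would otherwise enolise the far more acidic allyl ketone or attack the diazo ketone. The E alkene is made by a Claisen rearrangement so that the Cope step has the geometry it needs.
- A direct hydrogenation of the C8=C8a enone has no reliable face preference and leaves an epimerisable C8a centre. The ring fusion is therefore set by a hydroxyl-directed hydrogenation (steps 10 to 12).

Step 1
Reactants: 1 methacrolein; 2 ethynylmagnesium bromide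
Product: 3 2-methylpent-1-en-4-yn-3-ol
Conditions: THF, 0 °C; aq. NH4Cl
Reagents that add atoms: none
Why: 1,2-Addition of the acetylide Grignard reagent to the enal carbonyl gives the secondary enynol, whose stereocentre is lost in step 2, so the racemate is used.

Step 2
Reactants: 3 2-methylpent-1-en-4-yn-3-ol; 4 triethyl orthoacetate
Product: 6 ethyl (4E)-4-methylhept-4-en-6-ynoate, via ketene acetal 5 (not isolated)
Conditions: EtCO2H (5 mol %), neat, 140 °C, EtOH distilled off
Reagents that add atoms: none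
Why: Johnson–Claisen rearrangement, in which acid-catalysed exchange forms ketene acetal 5 and its chair-like [3,3] shift through the more nucleophilic methallyl arm (the propargyl arm reacts more slowly) places the alkynyl group equatorial and so gives the E-trisubstituted alkene that becomes C3a=C4.

Step 3
Reactants: 6 ethyl (4E)-4-methylhept-4-en-6-ynoate
Product: 7 ethyl (4E)-4-methyl-6-oxohept-4-enoate
Conditions: (Ph3P)AuCl (2 mol %), AgOTf (2 mol %), H2O (5 equiv), 1,4-dioxane, 60 °C
Reagents that add atoms: water (O)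
Why: Gold-catalysed (monovalent gold) Markovnikov hydration of the terminal alkyne gives the conjugated methyl ketone under near-neutral conditions that should leave the ester and the alkene geometry untouched.

Step 4
Reactants: 7 ethyl (4E)-4-methyl-6-oxohept-4-enoate
Product: 8 ethyl (4E)-6-[(tert-butyldimethylsilyl)oxy]-4-methylhepta-4,6-dienoate
Conditions: TBSOTf, Et3N, CH2Cl2, −78 → 0 °C
Reagents that add atoms: tert-butyldimethylsilyl trifluoromethanesulfonate (CC(C)(C)[Si](C)(C)OS(=O)(=O)C(F)(F)F)
Why: Soft enolisation, in which O-silylation of the enone is followed by amine deprotonation at the unhindered methyl group to give the 2-siloxydiene, while the ester is not enolised under these conditions.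

Step 5
Reactants: 8 ethyl (4E)-6-[(tert-butyldimethylsilyl)oxy]-4-methylhepta-4,6-dienoate
Product: 9 (4E)-6-[(tert-butyldimethylsilyl)oxy]-N-methoxy-N,4-dimethylhepta-4,6-dienamide
Conditions: MeNH(OMe)·HCl, iPrMgCl, THF, −20 °C
Reagents that add atoms: N,O-dimethylhydroxylamine hydrochloride (CNOC.Cl)
Why: Weinreb amide formation by aminolysis of the ester with the chloromagnesium amide proceeds at low temperature, at which the silyl dienol ether is inert to the hindered Grignard base.

Step 6
Reactants: 9 (4E)-6-[(tert-butyldimethylsilyl)oxy]-N-methoxy-N,4-dimethylhepta-4,6-dienamide; 10 allylmagnesium bromide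
Product: 11 (7E)-9-[(tert-butyldimethylsilyl)oxy]-7-methyldeca-1,7,9-trien-4-one
Conditions: THF, −78 °C; cold aq. NH4Cl
Reagents that add atoms: none
Why: Weinreb ketone synthesis, in which the chelated tetrahedral adduct resists a second addition and releases the β,γ-unsaturated allyl ketone only on cold neutral quench, which limits conjugation of the alkene.

Step 7
Reactants: 11 (7E)-9-[(tert-butyldimethylsilyl)oxy]-7-methyldeca-1,7,9-trien-4-one; 12 4-acetamidobenzenesulfonyl azide
Product: 13 (7E)-9-[(tert-butyldimethylsilyl)oxy]-3-diazo-7-methyldeca-1,7,9-trien-4-one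
Conditions: DBU, MeCN, 0 °C; used at once
Reagents that add atoms: none
Why: Regitz-type diazo transfer, in which DBU removes the proton flanked by the carbonyl and vinyl groups (a conjugated propenyl ketone isomer would give the same dienolate) and the sulfonyl azide transfers N2 to that carbon, the product being kept cold and used without storage because unsubstituted vinyl diazo compounds slowly cyclise to pyrazoles.

Step 8
Reactants: 13 (7E)-9-[(tert-butyldimethylsilyl)oxy]-3-diazo-7-methyldeca-1,7,9-trien-4-one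
Product: 15 (3aR)-5-[(tert-butyldimethylsilyl)oxy]-3a-methyl-3,3a,6,7-tetrahydroazulen-1(2H)-one, via divinylcyclopropane 14 (not isolated)
Conditions: Rh2(S-PTAD)4 (1 mol %), hexanes, slow addition of 13, 0 °C → rt; then toluene, 80 °C
Reagents that add atoms: none
Why: The dirhodium tetracarboxylate (divalent rhodium) expels N2 from 13 to give a vinyl-substituted acyl carbenoid at C8a, which adds across the tethered C3a=C4 alkene in a concerted, asynchronous [2+1] step; the closest known reaction type is the tandem cyclopropanation and divinylcyclopropane Cope rearrangement of vinyl diazo carbonyl compounds with dienes (a formal [4+3] cycloaddition) in its intramolecular form. The five-membered ring closes by this intramolecular cyclopropanation through the three-atom tether (bond C8a–C3a, giving bicyclo[3.1.0]hexan-2-one 14), and the seven-membered ring closes by the boat-like [3,3] shift of 14, which breaks C8a–C4 and forms C6–C7 with release of ring strain. The one stereocentre that survives, quaternary C3a, is set by the chiral carboxylate ligands, which choose the face of C3a=C4 that the carbenoid approaches. Chemoselectivity for the proximal alkene over the terminal enol ether alkene follows from the short tether, which allows only five-membered ring formation. Because C3a=C4 is E, the cyclopropane carries both alkenyl arms on one face, as the Cope step needs, and the heating period is included because the C3a methyl group on that same face crowds the boat transition state.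

Step 9
Reactants: 15 (3aR)-5-[(tert-butyldimethylsilyl)oxy]-3a-methyl-3,3a,6,7-tetrahydroazulen-1(2H)-one
Product: 16 (3aR)-5,5-(ethylenedioxy)-3a-methyl-3,3a,4,5,6,7-hexahydroazulen-1(2H)-one
Conditions: HOCH2CH2OH (5 equiv), CSA (5 mol %), 4 Å MS, CH2Cl2, 0 °C → rt
Reagents that add atoms: ethylene glycol (OCCO)
Why: Acid-catalysed acetal exchange at the silyl enol ether, in which protonation at C4 gives the C5 oxocarbenium ion that is trapped by the diol and loses silanol to close the dioxolane, whereas the conjugated C1 ketone does not ketalise without removal of water.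

Step 10
Reactants: 16 (3aR)-5,5-(ethylenedioxy)-3a-methyl-3,3a,4,5,6,7-hexahydroazulen-1(2H)-one
Product: 17 (1R,3aR)-5,5-(ethylenedioxy)-3a-methyl-1,2,3,3a,4,5,6,7-octahydroazulen-1-ol
Conditions: (S)-2-methyl-CBS-oxazaborolidine (20 mol %), catecholborane, toluene, −78 °C
Reagents that add atoms: none
Why: CBS reduction, in which the oxazaborolidine treats the alkenyl carbon C8a as the large and C2 as the small group flanking the C1 ketone, so that the (S)-catalyst should give the (1R)-alcohol with its hydroxyl on the α-face, a temporary stereocentre that serves only to direct step 11.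

Step 11
Reactants: 17 (1R,3aR)-5,5-(ethylenedioxy)-3a-methyl-1,2,3,3a,4,5,6,7-octahydroazulen-1-ol
Product: 18 (1R,3aR,8aR)-5,5-(ethylenedioxy)-3a-methyldecahydroazulen-1-ol
Conditions: [Ir(cod)(PCy3)(py)]PF6 (5 mol %), H2 (1 atm), CH2Cl2, 0 °C → rt
Reagents that add atoms: none
Why: Hydroxyl-directed homogeneous hydrogenation, in which the cationic iridium catalyst binds the allylic C1 hydroxyl and adds H2 to C8=C8a from the same (α) face, so that the C8a hydrogen is set trans to the C3a methyl group whatever the weak intrinsic bias of the bicyclic alkene.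

Step 12
Reactants: 18 (1R,3aR,8aR)-5,5-(ethylenedioxy)-3a-methyldecahydroazulen-1-ol
Product: 19 (3aR,8aR)-5,5-(ethylenedioxy)-3a-methyloctahydroazulen-1(2H)-one
Conditions: DMP (1,1,1-triacetoxy-1,1-dihydro-1,2-benziodoxol-3(1H)-one), pyridine, CH2Cl2, 0 °C → rt
Reagents that add atoms: none
Why: Oxidation of the secondary alcohol with the hypervalent iodine reagent under buffered, non-basic conditions returns the C1 ketone without epimerising the adjacent C8a centre.

Step 13
Reactants: 19 (3aR,8aR)-5,5-(ethylenedioxy)-3a-methyloctahydroazulen-1(2H)-one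
Product: 21 (3aR,8aR)-5,5-(ethylenedioxy)-3a-methyl-3,3a,4,5,6,7,8,8a-octahydroazulen-1-yl trifluoromethanesulfonate, via lithium enolate 20 (not isolated)
Conditions: LiN(iPr)2, THF, −78 °C (ketone added to base); then N-(5-chloropyridin-2-yl)bis(trifluoromethanesulfonimide), −78 → 0 °C
Reagents that add atoms: N-(5-chloropyridin-2-yl)bis(trifluoromethanesulfonimide) (FC(F)(F)S(=O)(=O)N(c1ccc(Cl)cn1)S(=O)(=O)C(F)(F)F)
Why: Kinetic deprotonation by the hindered amide base at −78 °C removes a C2 proton and not the tertiary C8a proton, so the enolate is trapped as the C1–C2 enol triflate with the ring fusion intact.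

Step 14
Reactants: 21 (3aR,8aR)-5,5-(ethylenedioxy)-3a-methyl-3,3a,4,5,6,7,8,8a-octahydroazulen-1-yl trifluoromethanesulfonate; 22 tributyl(1-ethoxyethenyl)stannane
Product: 24 1-[(3aR,8aR)-5,5-(ethylenedioxy)-3a-methyl-3,3a,4,5,6,7,8,8a-octahydroazulen-1-yl]ethan-1-one, via ethoxydiene 23 (not isolated)
Conditions: Pd(PPh3)4 (5 mol %), LiCl, THF, 65 °C; then aq. oxalic acid, THF, 0 °C
Reagents that add atoms: water (O)
Why: Stille coupling of the alkenyl triflate (zerovalent palladium, chloride additive) introduces the 1-ethoxyvinyl group, and brief mild acid hydrolyses this enol ether far faster than the dioxolane to give the methyl enone.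

Step 15
Reactants: 24 1-[(3aR,8aR)-5,5-(ethylenedioxy)-3a-methyl-3,3a,4,5,6,7,8,8a-octahydroazulen-1-yl]ethan-1-one
Product: 25 1-[(1S,3aR,8aS)-5,5-(ethylenedioxy)-3a-methyldecahydroazulen-1-yl]ethan-1-one
Conditions: H2 (1 atm), Pd/C (10 %), EtOAc, rt
Reagents that add atoms: none
Why: Heterogeneous hydrogenation of the conjugated C1=C2 alkene should occur from the α-face, away from the axial C3a methyl group and the C8 methylene on the β-face, so that the C1 hydrogen becomes cis to the C8a hydrogen and the acetyl group takes the β-position required for the side chain.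

Step 16
Reactants: 26 (S)-2-hydroxy-1,2,2-triphenylethyl acetate; 1 methacrolein
Product: 28 (1S)-2-hydroxy-1,2,2-triphenylethyl (3S)-3-hydroxy-4-methylpent-4-enoate, via dilithium enolate 27 (not isolated)
Conditions: LiN(iPr)2 (2.2 equiv), THF, −78 → 0 °C; then 1, −100 °C; aq. NH4Cl; recrystallisation
Reagents that add atoms: none
Why: Auxiliary-controlled acetate aldol addition, in which the doubly deprotonated chiral acetate adds to methacrolein with the facial preference assumed above, so that the (S)-auxiliary should give the (3S)-carbinol that becomes the acetoxy-bearing carbon of the side chain.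

Step 17
Reactants: 28 (1S)-2-hydroxy-1,2,2-triphenylethyl (3S)-3-hydroxy-4-methylpent-4-enoate
Product: 29 (1S)-2-hydroxy-1,2,2-triphenylethyl (3S)-3-[(tert-butyldimethylsilyl)oxy]-4-methylpent-4-enoate
Conditions: TBSCl, imidazole, DMF, rt
Reagents that add atoms: tert-butyldimethylsilyl chloride (CC(C)(C)[Si](C)(C)Cl)
Why: Imidazole-promoted silylation protects the secondary allylic alcohol, while the tertiary diphenylcarbinol of the auxiliary is too hindered to react.

Step 18
Reactants: 29 (1S)-2-hydroxy-1,2,2-triphenylethyl (3S)-3-[(tert-butyldimethylsilyl)oxy]-4-methylpent-4-enoate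
Product: 30 (3S)-3-[(tert-butyldimethylsilyl)oxy]-4-methylpent-4-en-1-ol
Conditions: LiAlH4, Et2O, 0 °C
Reagents that add atoms: none
Why: Hydride reduction of the ester releases the primary alcohol and the auxiliary diol, which is separated, and leaves the silyl ether and the stereocentre untouched.

Step 19
Reactants: 30 (3S)-3-[(tert-butyldimethylsilyl)oxy]-4-methylpent-4-en-1-ol
Product: 31 (3S)-5-bromo-3-[(tert-butyldimethylsilyl)oxy]-2-methylpent-1-ene
Conditions: CBr4, PPh3, CH2Cl2, 0 °C
Reagents that add atoms: carbon tetrabromide (BrC(Br)(Br)Br)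
Why: Appel bromination of the primary alcohol proceeds by SN2 displacement of the alkoxyphosphonium ion and leaves the allylic silyl ether intact.

Step 20
Reactants: 31 (3S)-5-bromo-3-[(tert-butyldimethylsilyl)oxy]-2-methylpent-1-ene; 25 1-[(1S,3aR,8aS)-5,5-(ethylenedioxy)-3a-methyldecahydroazulen-1-yl]ethan-1-one
Product: 33 (1S,3aR,8aS)-1-[(2S,5S)-5-[(tert-butyldimethylsilyl)oxy]-2-hydroxy-6-methylhept-6-en-2-yl]-5,5-(ethylenedioxy)-3a-methyldecahydroazulene, via organomagnesium bromide 32 (not isolated)
Conditions: Mg, THF, rt; then 25, THF, −78 → 0 °C; aq. NH4Cl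
Reagents that add atoms: none
Why: Grignard addition to the methyl ketone under Felkin–Anh control, in which C8a (the largest C1 substituent) lies anti to the nucleophile and the reagent passes the C1 hydrogen, should give the (S)-configured tertiary carbinol, while low temperature favours addition over enolisation and the dioxolane protects C5.

Step 21
Reactants: 33 (1S,3aR,8aS)-1-[(2S,5S)-5-[(tert-butyldimethylsilyl)oxy]-2-hydroxy-6-methylhept-6-en-2-yl]-5,5-(ethylenedioxy)-3a-methyldecahydroazulene
Product: 34 (1S,3aR,8aS)-1-[(2S,5S)-5-[(tert-butyldimethylsilyl)oxy]-2-hydroxy-6-methylhept-6-en-2-yl]-3a-methyloctahydroazulen-5(1H)-one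
Conditions: PPTS, acetone/H2O, 50 °C
Reagents that add atoms: water (O)
Why: Mild acid-catalysed hydrolysis of the dioxolane frees the C5 ketone, the pyridinium acid being too weak to ionise the tertiary alcohol or to cleave the allylic silyl ether.

Step 22
Reactants: 34 (1S,3aR,8aS)-1-[(2S,5S)-5-[(tert-butyldimethylsilyl)oxy]-2-hydroxy-6-methylhept-6-en-2-yl]-3a-methyloctahydroazulen-5(1H)-one
Product: 37 (1S,3aR,8aS)-1-[(2S,5S)-5-[(tert-butyldimethylsilyl)oxy]-2-hydroxy-6-methylhept-6-en-2-yl]-3a-methyl-6-methylideneoctahydroazulen-5(1H)-one, via Mannich base 35 (not isolated), via ammonium iodide 36 (not isolated)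
Conditions: LiN(iPr)2 (2.3 equiv), THF, −78 °C; [Me2N=CH2]I, −78 °C → rt; then MeI, CH2Cl2, rt; then aq. NaHCO3
Reagents that add atoms: N,N-dimethylmethyleneiminium iodide (C=[N+](C)C.[I-])
Why: α-Methylenation by Mannich reaction and Hofmann-type elimination, in which the first equivalent of base deprotonates the tertiary hydroxyl, the second forms the kinetic enolate at C6 (C4 is neopentylic, next to quaternary C3a), the iminium salt aminomethylates it, and N-methylation followed by mild base expels trimethylamine to give the exocyclic enone.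

Step 23
Reactants: 37 (1S,3aR,8aS)-1-[(2S,5S)-5-[(tert-butyldimethylsilyl)oxy]-2-hydroxy-6-methylhept-6-en-2-yl]-3a-methyl-6-methylideneoctahydroazulen-5(1H)-one
Product: 38 (1S,3aR,5S,8aS)-1-[(2S,5S)-5-[(tert-butyldimethylsilyl)oxy]-2-hydroxy-6-methylhept-6-en-2-yl]-3a-methyl-6-methylidenedecahydroazulen-5-ol
Conditions: (R)-2-methyl-CBS-oxazaborolidine (20 mol %), catecholborane (3 equiv), toluene, −78 °C
Reagents that add atoms: none
Why: CBS reduction of the α-methylene ketone, with the alkenyl carbon C6 as the large and C4 as the small group, should give with the (R)-catalyst the (5S)-allylic alcohol (hydroxyl on the α-face) by reagent-controlled 1,2-reduction, and catecholborane at low temperature does not hydroborate the two 1,1-disubstituted alkenes.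

Step 24
Reactants: 38 (1S,3aR,5S,8aS)-1-[(2S,5S)-5-[(tert-butyldimethylsilyl)oxy]-2-hydroxy-6-methylhept-6-en-2-yl]-3a-methyl-6-methylidenedecahydroazulen-5-ol
Product: 39 (1S,3aR,5S,8aS)-1-[(2S,5S)-2,5-dihydroxy-6-methylhept-6-en-2-yl]-3a-methyl-6-methylidenedecahydroazulen-5-ol
Conditions: Bu4NF, THF, 0 °C → rt
Reagents that add atoms: none
Why: Fluoride-mediated cleavage of the silyl ether liberates the side-chain allylic alcohol without affecting the alkenes or the other hydroxyl groups.

Step 25
Reactants: 39 (1S,3aR,5S,8aS)-1-[(2S,5S)-2,5-dihydroxy-6-methylhept-6-en-2-yl]-3a-methyl-6-methylidenedecahydroazulen-5-ol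
Product: 40 (1S,3aR,5S,8aS)-1-[(2S,5S)-5-acetoxy-2-hydroxy-6-methylhept-6-en-2-yl]-3a-methyl-6-methylidenedecahydroazulen-5-yl acetate
Conditions: Ac2O, pyridine, DMAP (5 mol %), CH2Cl2, 0 °C → rt
Reagents that add atoms: acetic anhydride (CC(=O)OC(C)=O)
Why: Nucleophile-catalysed acylation esterifies the two secondary allylic alcohols, while the hindered tertiary alcohol should not react under these mild conditions, which gives the target.

Compound list
1 | methacrolein (2-methylprop-2-enal) | C=C(C)C=O | starting material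
2 | ethynylmagnesium bromide | C#C[Mg]Br | starting material
3 | 2-methylpent-1-en-4-yn-3-ol (racemic) | C=C(C)C(O)C#C | intermediate
4 | triethyl orthoacetate | CCOC(C)(OCC)OCC | starting material
5 | 3-[(1-ethoxyethenyl)oxy]-2-methylpent-1-en-4-yne (racemic ketene acetal; not isolated) | C=C(OCC)OC(C#C)C(C)=C | intermediate
6 | ethyl (4E)-4-methylhept-4-en-6-ynoate | CCOC(=O)CC/C(C)=C/C#C | intermediate
7 | ethyl (4E)-4-methyl-6-oxohept-4-enoate | CCOC(=O)CC/C(C)=C/C(C)=O | intermediate
8 | ethyl (4E)-6-[(tert-butyldimethylsilyl)oxy]-4-methylhepta-4,6-dienoate | CCOC(=O)CC/C(C)=C/C(=C)O[Si](C)(C)C(C)(C)C | intermediate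
9 | (4E)-6-[(tert-butyldimethylsilyl)oxy]-N-methoxy-N,4-dimethylhepta-4,6-dienamide | CON(C)C(=O)CC/C(C)=C/C(=C)O[Si](C)(C)C(C)(C)C | intermediate
10 | allylmagnesium bromide | C=CC[Mg]Br | starting material
11 | (7E)-9-[(tert-butyldimethylsilyl)oxy]-7-methyldeca-1,7,9-trien-4-one | C=CCC(=O)CC/C(C)=C/C(=C)O[Si](C)(C)C(C)(C)C | intermediate
12 | 4-acetamidobenzenesulfonyl azide | CC(=O)Nc1ccc(cc1)S(=O)(=O)N=[N+]=[N-] | starting material
13 | (7E)-9-[(tert-butyldimethylsilyl)oxy]-3-diazo-7-methyldeca-1,7,9-trien-4-one | C=CC(=[N+]=[N-])C(=O)CC/C(C)=C/C(O[Si](C)(C)C(C)(C)C)=C | intermediate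
14 | 6-{1-[(tert-butyldimethylsilyl)oxy]ethenyl}-1-ethenyl-5-methylbicyclo[3.1.0]hexan-2-one; the 1-ethenyl, 5-methyl and 6-alkenyl groups all on the exo face (not isolated) | O=C1CC[C@]2(C)[C@@H](C(=C)O[Si](C)(C)C(C)(C)C)[C@]12C=C | intermediate
15 | (3aR)-5-[(tert-butyldimethylsilyl)oxy]-3a-methyl-3,3a,6,7-tetrahydroazulen-1(2H)-one | O=C1CC[C@]2(C)C=C(O[Si](C)(C)C(C)(C)C)CCC=C12 | intermediate
16 | (3aR)-5,5-(ethylenedioxy)-3a-methyl-3,3a,4,5,6,7-hexahydroazulen-1(2H)-one | O=C1CC[C@]2(C)CC3(OCCO3)CCC=C12 | intermediate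
17 | (1R,3aR)-5,5-(ethylenedioxy)-3a-methyl-1,2,3,3a,4,5,6,7-octahydroazulen-1-ol; 1α-OH | O[C@@H]1CC[C@]2(C)CC3(OCCO3)CCC=C12 | intermediate
18 | (1R,3aR,8aR)-5,5-(ethylenedioxy)-3a-methyldecahydroazulen-1-ol; 1α-OH; 8aα-H; trans-fused | O[C@@H]1CC[C@]2(C)CC3(OCCO3)CCC[C@@H]12 | intermediate
19 | (3aR,8aR)-5,5-(ethylenedioxy)-3a-methyloctahydroazulen-1(2H)-one; trans-fused | O=C1CC[C@]2(C)CC3(OCCO3)CCC[C@@H]12 | intermediate
20 | lithium (3aR,8aR)-5,5-(ethylenedioxy)-3a-methyl-3,3a,4,5,6,7,8,8a-octahydroazulen-1-olate (not isolated) | [Li+].[O-]C1=CC[C@]2(C)CC3(OCCO3)CCC[C@@H]12 | intermediate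
21 | (3aR,8aR)-5,5-(ethylenedioxy)-3a-methyl-3,3a,4,5,6,7,8,8a-octahydroazulen-1-yl trifluoromethanesulfonate | O=S(=O)(OC1=CC[C@]2(C)CC3(OCCO3)CCC[C@@H]12)C(F)(F)F | intermediate
22 | tributyl(1-ethoxyethenyl)stannane | CCCC[Sn](CCCC)(CCCC)C(=C)OCC | starting material
23 | (3aR,8aR)-1-(1-ethoxyethenyl)-5,5-(ethylenedioxy)-3a-methyl-3,3a,4,5,6,7,8,8a-octahydroazulene (not isolated) | CCOC(=C)C1=CC[C@]2(C)CC3(OCCO3)CCC[C@@H]12 | intermediate
24 | 1-[(3aR,8aR)-5,5-(ethylenedioxy)-3a-methyl-3,3a,4,5,6,7,8,8a-octahydroazulen-1-yl]ethan-1-one | CC(=O)C1=CC[C@]2(C)CC3(OCCO3)CCC[C@@H]12 | intermediate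
25 | 1-[(1S,3aR,8aS)-5,5-(ethylenedioxy)-3a-methyldecahydroazulen-1-yl]ethan-1-one; 1β-acetyl; 8aα-H | CC(=O)[C@H]1CC[C@]2(C)CC3(OCCO3)CCC[C@@H]12 | intermediate
26 | (S)-2-hydroxy-1,2,2-triphenylethyl acetate | CC(=O)O[C@@H](c1ccccc1)C(O)(c1ccccc1)c1ccccc1 | starting material
27 | dilithium enolate of 26 (not isolated) | [Li+].[Li+].C=C([O-])O[C@@H](c1ccccc1)C([O-])(c1ccccc1)c1ccccc1 | intermediate
28 | (1S)-2-hydroxy-1,2,2-triphenylethyl (3S)-3-hydroxy-4-methylpent-4-enoate | C=C(C)[C@H](CC(=O)O[C@@H](c1ccccc1)C(O)(c1ccccc1)c1ccccc1)O | intermediate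
29 | (1S)-2-hydroxy-1,2,2-triphenylethyl (3S)-3-[(tert-butyldimethylsilyl)oxy]-4-methylpent-4-enoate | C=C(C)[C@H](CC(=O)O[C@@H](c1ccccc1)C(O)(c1ccccc1)c1ccccc1)O[Si](C)(C)C(C)(C)C | intermediate
30 | (3S)-3-[(tert-butyldimethylsilyl)oxy]-4-methylpent-4-en-1-ol | C=C(C)[C@H](CCO)O[Si](C)(C)C(C)(C)C | intermediate
31 | (3S)-5-bromo-3-[(tert-butyldimethylsilyl)oxy]-2-methylpent-1-ene | C=C(C)[C@H](CCBr)O[Si](C)(C)C(C)(C)C | intermediate
32 | [(3S)-3-[(tert-butyldimethylsilyl)oxy]-4-methylpent-4-en-1-yl]magnesium bromide (not isolated) | C=C(C)[C@H](CC[Mg]Br)O[Si](C)(C)C(C)(C)C | intermediate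
33 | (1S,3aR,8aS)-1-[(2S,5S)-5-[(tert-butyldimethylsilyl)oxy]-2-hydroxy-6-methylhept-6-en-2-yl]-5,5-(ethylenedioxy)-3a-methyldecahydroazulene | C=C(C)[C@H](CC[C@](C)(O)[C@H]1CC[C@]2(C)CC3(OCCO3)CCC[C@@H]12)O[Si](C)(C)C(C)(C)C | intermediate
34 | (1S,3aR,8aS)-1-[(2S,5S)-5-[(tert-butyldimethylsilyl)oxy]-2-hydroxy-6-methylhept-6-en-2-yl]-3a-methyloctahydroazulen-5(1H)-one | C=C(C)[C@H](CC[C@](C)(O)[C@H]1CC[C@]2(C)CC(=O)CCC[C@@H]12)O[Si](C)(C)C(C)(C)C | intermediate
35 | 6-[(dimethylamino)methyl] derivative of 34 (C6 epimers; not isolated) | C=C(C)[C@H](CC[C@](C)(O)[C@H]1CC[C@]2(C)CC(=O)C(CN(C)C)CC[C@@H]12)O[Si](C)(C)C(C)(C)C | intermediate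
36 | 6-[(trimethylammonio)methyl] derivative of 34 as the iodide (C6 epimers; not isolated) | C=C(C)[C@H](CC[C@](C)(O)[C@H]1CC[C@]2(C)CC(=O)C(C[N+](C)(C)C)CC[C@@H]12)O[Si](C)(C)C(C)(C)C.[I-] | intermediate
37 | (1S,3aR,8aS)-1-[(2S,5S)-5-[(tert-butyldimethylsilyl)oxy]-2-hydroxy-6-methylhept-6-en-2-yl]-3a-methyl-6-methylideneoctahydroazulen-5(1H)-one | C=C(C)[C@H](CC[C@](C)(O)[C@H]1CC[C@]2(C)CC(=O)C(=C)CC[C@@H]12)O[Si](C)(C)C(C)(C)C | intermediate
38 | (1S,3aR,5S,8aS)-1-[(2S,5S)-5-[(tert-butyldimethylsilyl)oxy]-2-hydroxy-6-methylhept-6-en-2-yl]-3a-methyl-6-methylidenedecahydroazulen-5-ol | C=C(C)[C@H](CC[C@](C)(O)[C@H]1CC[C@]2(C)C[C@H](O)C(=C)CC[C@@H]12)O[Si](C)(C)C(C)(C)C | intermediate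
39 | (1S,3aR,5S,8aS)-1-[(2S,5S)-2,5-dihydroxy-6-methylhept-6-en-2-yl]-3a-methyl-6-methylidenedecahydroazulen-5-ol | C=C(C)[C@H](CC[C@](C)(O)[C@H]1CC[C@]2(C)C[C@H](O)C(=C)CC[C@@H]12)O | intermediate
40 | (1S,3aR,5S,8aS)-1-[(2S,5S)-5-acetoxy-2-hydroxy-6-methylhept-6-en-2-yl]-3a-methyl-6-methylidenedecahydroazulen-5-yl acetate (CNP0151143.1) | C=C(C)[C@H](CC[C@](C)(O)[C@H]1CC[C@]2(C)C[C@H](OC(C)=O)C(=C)CC[C@@H]12)OC(C)=O | target

Total step count: 25 (21 in the main line, 4 for the side-chain bromide 31).
Longest linear sequence: 21 steps (steps 1–15, then 20–25).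

Steps most likely to fail

1. Step 8. The chiral catalyst may discriminate poorly between the two faces of the trisubstituted alkene in this intramolecular cyclopropanation, so that the material is formed with low enantiomeric purity. Fallback: setting out from 13, decomposition with achiral Rh2(OAc)4 under the same thermal regime would give racemic 5-[(tert-butyldimethylsilyl)oxy]-3a-methyl-3,3a,6,7-tetrahydroazulen-1(2H)-one F1. Acetal exchange as in step 9 would give racemic 5,5-(ethylenedioxy)-3a-methyl-3,3a,4,5,6,7-hexahydroazulen-1(2H)-one F2. The reagent-controlled CBS reduction of step 10 should then fix C1 as R in both enantiomers and so turn them into two diastereomeric allylic alcohols, 17 and (1R,3aS)-5,5-(ethylenedioxy)-3a-methyl-1,2,3,3a,4,5,6,7-octahydroazulen-1-ol F3. These would be separated by chromatography, and the route is rejoined at 17.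

2. Step 20. The organomagnesium reagent may attack the face of the acetyl group that the Felkin–Anh model disfavours, or may enolise the ketone. Fallback, for the case that the preference proves to be for the undesired face: the two carbon groups are introduced in the opposite order, so that the same facial preference delivers the other carbinol epimer. Setting out from triflate 21, palladium-catalysed aminocarbonylation (Pd(OAc)2, dppp, CO, MeNH(OMe)·HCl, Et3N, DMF) would give (3aR,8aR)-5,5-(ethylenedioxy)-N-methoxy-N,3a-dimethyl-3,3a,4,5,6,7,8,8a-octahydroazulene-1-carboxamide F4. Hydrogenation from the α-face (H2, Pd/C) would give (1S,3aR,8aS)-5,5-(ethylenedioxy)-N-methoxy-N,3a-dimethyldecahydroazulene-1-carboxamide F5. Addition of organomagnesium bromide 32 would give (4S)-4-[(tert-butyldimethylsilyl)oxy]-1-[(1S,3aR,8aS)-5,5-(ethylenedioxy)-3a-methyldecahydroazulen-1-yl]-5-methylhex-5-en-1-one F6. Methylmagnesium bromide at −78 °C would then form the tertiary carbinol with methyl as the incoming group, and the route is rejoined at 33.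

3. Step 23. The facial bias of the substrate (the axial C3a methyl group shields the β-face of C5) may oppose the catalyst and erode the selectivity at C5. Fallback: setting out from 37, a substrate-controlled 1,2-reduction (NaBH4, CeCl3·7H2O, MeOH, −78 °C) should then give mainly the C5 epimer, (1S,3aR,5R,8aS)-1-[(2S,5S)-5-[(tert-butyldimethylsilyl)oxy]-2-hydroxy-6-methylhept-6-en-2-yl]-3a-methyl-6-methylidenedecahydroazulen-5-ol F7. Mitsunobu inversion with acetic acid (PPh3, DIAD, AcOH, toluene, 0 °C) would give (1S,3aR,5S,8aS)-1-[(2S,5S)-5-[(tert-butyldimethylsilyl)oxy]-2-hydroxy-6-methylhept-6-en-2-yl]-3a-methyl-6-methylidenedecahydroazulen-5-yl acetate F8. Desilylation (Bu4NF, AcOH, THF) would give (1S,3aR,5S,8aS)-1-[(2S,5S)-2,5-dihydroxy-6-methylhept-6-en-2-yl]-3a-methyl-6-methylidenedecahydroazulen-5-yl acetate F9. Acetylation of the remaining secondary alcohol (Ac2O, pyridine) rejoins the route at 40.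

Further compounds
F1 | step 8 | racemic 5-[(tert-butyldimethylsilyl)oxy]-3a-methyl-3,3a,6,7-tetrahydroazulen-1(2H)-one | O=C1CCC2(C)C=C(O[Si](C)(C)C(C)(C)C)CCC=C12
F2 | step 8 | racemic 5,5-(ethylenedioxy)-3a-methyl-3,3a,4,5,6,7-hexahydroazulen-1(2H)-one | O=C1CCC2(C)CC3(OCCO3)CCC=C12
F3 | step 8 | (1R,3aS)-5,5-(ethylenedioxy)-3a-methyl-1,2,3,3a,4,5,6,7-octahydroazulen-1-ol | O[C@@H]1CC[C@@]2(C)CC3(OCCO3)CCC=C12
F4 | step 20 | (3aR,8aR)-5,5-(ethylenedioxy)-N-methoxy-N,3a-dimethyl-3,3a,4,5,6,7,8,8a-octahydroazulene-1-carboxamide | CON(C)C(=O)C1=CC[C@]2(C)CC3(OCCO3)CCC[C@@H]12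
F5 | step 20 | (1S,3aR,8aS)-5,5-(ethylenedioxy)-N-methoxy-N,3a-dimethyldecahydroazulene-1-carboxamide | CON(C)C(=O)[C@H]1CC[C@]2(C)CC3(OCCO3)CCC[C@@H]12
F6 | step 20 | (4S)-4-[(tert-butyldimethylsilyl)oxy]-1-[(1S,3aR,8aS)-5,5-(ethylenedioxy)-3a-methyldecahydroazulen-1-yl]-5-methylhex-5-en-1-one | C=C(C)[C@H](CCC(=O)[C@H]1CC[C@]2(C)CC3(OCCO3)CCC[C@@H]12)O[Si](C)(C)C(C)(C)C
F7 | step 23 | (1S,3aR,5R,8aS)-1-[(2S,5S)-5-[(tert-butyldimethylsilyl)oxy]-2-hydroxy-6-methylhept-6-en-2-yl]-3a-methyl-6-methylidenedecahydroazulen-5-ol | C=C(C)[C@H](CC[C@](C)(O)[C@H]1CC[C@]2(C)C[C@@H](O)C(=C)CC[C@@H]12)O[Si](C)(C)C(C)(C)C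
F8 | step 23 | (1S,3aR,5S,8aS)-1-[(2S,5S)-5-[(tert-butyldimethylsilyl)oxy]-2-hydroxy-6-methylhept-6-en-2-yl]-3a-methyl-6-methylidenedecahydroazulen-5-yl acetate | C=C(C)[C@H](CC[C@](C)(O)[C@H]1CC[C@]2(C)C[C@H](OC(C)=O)C(=C)CC[C@@H]12)O[Si](C)(C)C(C)(C)C
F9 | step 23 | (1S,3aR,5S,8aS)-1-[(2S,5S)-2,5-dihydroxy-6-methylhept-6-en-2-yl]-3a-methyl-6-methylidenedecahydroazulen-5-yl acetate | C=C(C)[C@H](CC[C@](C)(O)[C@H]1CC[C@]2(C)C[C@H](OC(C)=O)C(=C)CC[C@@H]12)O
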